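# Bromoiesol A by a nitrogen linchpin at the central ring: design of the route

Ring atoms are written in lower case so that they cannot be mistaken for compound labels. Ring A is the phenol ring: a1 C–OH, a2 C–O to ring B, a3 and a5 C–Br. Ring B is the central ring: b1 C–O to ring A, b2 C–O to ring C, b3–b5 C–Br, b6 C–H. Ring C is the end ring: c1 C–O, c2 and c4 C–Br. Compounds 1–12 are those of the steps; the target is 12.

## The problem

Bromoiesol A (12) consists of three benzene rings joined by two diaryl ether oxygens that sit on the neighbouring carbons b1 and b2 of ring B. It has no stereocenter, so nothing has to be controlled in space and everything in position. Rings A and C are easy, because their bromines lie ortho and para to an oxygen (a3/a5 to the a2 oxygen, c2/c4 to the c1 oxygen), the pattern that phenol bromination gives and that purchasable building blocks already hold. Ring B is the difficulty: it carries three adjacent bromines at b3, b4 and b5 beside the diether and a single hydrogen at b6, and its two ether oxygens direct ortho to b6 and b3 and para to b4 and b5, so they cannot be trusted to fill b3 and spare b6. Both ether bonds are crowded, since b1 and b2 are neighbours, b2 has b3–Br on its other side, and a2 lies between a1–O and a3–Br. Seven aryl C–Br bonds must survive, which excludes metal-catalysed etherification, catalytic hydrogenation and organolithium or Grignard reagents, and the a1 hydroxyl must stay masked while electrophilic bromine is present, because a free phenol would draw bromine to a4 and a6. The feature that opens the structure is b4, para to the b1 oxygen and flanked by b3 and b5: a nitrogen there serves three times, as a nitro group that activates b1 for nucleophilic substitution, as an amino group whose para position is blocked and whose two ortho positions are exactly where bromine is wanted, and as a diazonium group that leaves in exchange for the third bromine.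

## Retrosynthesis

**a1–O–CH3 bond.** The last operation should touch only the phenol, so 12 is traced back to its methyl ether 11. A benzyl ether would call for hydrogenolysis, which the C–Br bonds forbid, and a silyl ether would not outlast a carbonate-mediated ether formation. The methyl ether survives every step, comes ready-made in building block 6, and keeps ring A a twice-brominated anisole, far less nucleophilic than the aniline of the key step. The forward reaction must cleave one sp3 C–O bond with a boron trihalide; the two diaryl ether bonds offer no sp3 carbon and should stay.

**b4–Br bond.** The central bromine of 11 is exchanged for an amino group, which leads to aniline 9 through diazonium salt 10. Direct bromination at b4 of a b3,b5-dibromide has nothing in its favour: the site lies between two bromines on a deactivated ring. The forward step is a Sandmeyer exchange. The aryl radical from 10 has bromine on both sides and the ether oxygens meta and para, so it cannot close onto a neighbouring aryl ether.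

**b3–Br and b5–Br bonds (key disconnection).** Both flanking bromines of 9 are removed together, giving the triaryl aniline 8. The neighbouring option, bromination before the ethers are made, would flank the nitro group with two bromines and twist it out of conjugation just when it is needed to activate b1. Brominating after the nitrogen has gone would return to the b3/b6 ambiguity. The precursor is lighter by two bromines and has an unsubstituted b3–b6 edge. The forward reaction must pick ring B over rings A and C, and b3 over b6.

**N–O bonds.** Aniline 8 comes from nitro compound 7. The reduction must leave four aryl bromides alone, so a dissolving-metal method with iron is chosen over hydrogenation.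

**b1–O bond.** Compound 7 is cut between b1 and the ether oxygen into aryl fluoride 5 and phenol 6. This bond, not b2–O, is cut here because b1 is para to the nitro group and so open to addition–elimination, while b2 is meta and inert. The cut removes ring A with both bromines and the masked hydroxyl in one purchasable piece. The forward reaction asks a di-ortho-substituted, weakly basic phenoxide to add to a carbon with an aryloxy neighbour.

**O–c1 bond.** Fluoride 5 is cut between the b2 oxygen and ring C into phenol 4 and iodonium salt 3. Neither ring is activated for substitution at this bond, and a copper- or palladium-mediated coupling would have to tell C–I from two C–Br bonds. Ring C is therefore delivered as an aryl cation equivalent on trivalent iodine, without a transition metal. This ether must be made before the b1–O bond, because the free phenoxide of 4 would switch off substitution on its own ring. The phenoxide must take the dibromophenyl group and not the dummy aryl, and must not attack the fluoride of 5.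

**I–C bond of the reagent.** Salt 3 goes back to aryl iodide 1 through the hydroxy(tosyloxy)iodane 2. The second aryl group on iodine is an electron-rich trimethoxyphenyl dummy, chosen so that the electron-poor, ortho-substituted dibromophenyl group is the one transferred.

## Roads not taken

Alternative 1: Ring C is cut at two adjacent atoms, the O–c1 and c2–Br bonds, back to an aryne. In the forward key step benzyne A4, set free by fluoride from silyl triflate A3, would accept the ring B phenoxide oxygen at one carbon and a bromine at the other. Both would come from tetrabromodienone A2, and the product would be diaryl ether A1.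
- Merits: an ether bond and a C–Br bond form in one metal-free operation. The contiguous tribromide is already in A2, which exhaustive phenol bromination should supply. That is a shorter way to three adjacent bromines than the nitro, amino, diazonium sequence, and in this respect this road is better.
- Weak points: the union of A4 with a bromodienone that acts as both oxygen and bromine donor is not an established reaction. Fluoride can attack A2 directly, and the aryl anion formed after oxygen addition can be protonated before it finds bromine.
- A1 lacks the c4 bromine. Adding it later must favour ring C over b6, which in A1 is ortho to a methoxy group.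
- The b1 oxygen of A1 is a methyl ether. After its cleavage the crowded b1–O–a2 bond remains, with no activating group and a ring A electrophile that is not on the shelf.
- Comparison: the chosen plan makes that bond by nitro-activated substitution with purchasable 6 and uses only known reaction types. It pays with two functional-group steps at nitrogen.

Alternative 2: Ring A itself is dissected at a2–a3 and a1–a6 into an alkyne and a pyrone. Forward, alkynylboronate A6, whose alkyne carries the b1 oxygen, would combine with 3,5-dibromo-2-pyrone A7 in a (4+2) cycloaddition, and decarboxylation of the adduct would aromatise it to arylboronate A5. Oxidation of the C–B bond of A5 would then give the a1 hydroxyl.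
- Merits: no crowded ether has to be formed at a2, because the oxygen arrives on the alkyne. The ring A bromines come fixed in A7. The end-game, a mild C–B oxidation, is gentler than the boron trihalide of the chosen plan, and here this road is better.
- Weak points: A6 needs the complete B/C part with its contiguous tribromide, so the central problem is untouched, while the ring being built is the one available ready-made in 6.
- Making an aryl ynol ether and borylating its terminus calls for strong bases or organolithium reagents, which five aryl bromides would not survive.
- The cycloaddition has two orientations, with only the polarisation of the alkyne of A6 to place the oxygen-bearing carbon at C3 of A7. It also needs heat that an ynol ether tolerates poorly.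
- Comparison: the chosen plan has the harsher last step but solves ring B and builds no ring.

Alternative 3: The b3 carbon is taken out of ring B, at the b2–b3 and b3–b4 bonds, leaving a five-membered ring. Forward, the alkene of the racemic bromo enone A9 would be cyclopropanated with the CBr2 unit of phenyl(tribromomethyl)mercury A10. Opening of the three-membered ring and dehydrobromination would expand the cyclopentenone to the six-membered ring B, which would appear as phenol A8.
- Merits: the b3 bromine arrives on the inserted carbon, so its position is beyond doubt. The b1 oxygen appears as a free phenol in A8, and ring C is complete.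
- Weak points: A8 has hydrogen at b4. The central bromine must then go in para to the b1 hydroxyl, between two bromines, in competition with b6 ortho to that hydroxyl, so the original ambiguity returns.
- An electrophilic carbene is poorly matched to an enone, the allylic bromide of A9 is labile, and A10 is a stoichiometric organomercury reagent.
- The b1–O–a2 bond is still to be made with a ring A electrophile.
- Comparison: the chosen plan fixes all three ring B bromines through one substituent and uses only aromatic building blocks.

Key step: step 5

Assumption: compounds 1, 4 and 6 are taken as purchasable; 6 (4,6-dibromoguaiacol) already carries the two ring A bromines ortho and para to its free hydroxyl.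

## Route

Step 1
Reactants: 1 2,4-dibromo-1-iodobenzene
Product: 3 (2,4-dibromophenyl)(2,4,6-trimethoxyphenyl)iodonium 4-methylbenzenesulfonate, via 2,4-dibromo-1-[hydroxy(tosyloxy)iodo]benzene 2 (not isolated)
Conditions: mCPBA, TsOH·H2O, MeCN, 77 °C; then 1,3,5-trimethoxybenzene, 77 °C; Et2O trituration
Reagents that add atoms: p-toluenesulfonic acid monohydrate, Cc1ccc(cc1)S(=O)(=O)O.O; 1,3,5-trimethoxybenzene, COc1cc(OC)cc(OC)c1; mCPBA, OOC(=O)c1cccc(Cl)c1 (oxygen of the hydroxy ligand of 2 only)
Why: The peracid oxidises the aryl iodide to trivalent iodine, captured as the hydroxy(tosyloxy)iodane 2, which then substitutes the very electron-rich trimethoxybenzene in an electrophilic aromatic substitution (one-pot diaryliodonium salt synthesis). The tosylate salt should precipitate and need no chromatography.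

Step 2
Reactants: 4 2-fluoro-5-nitrophenol; 3 (2,4-dibromophenyl)(2,4,6-trimethoxyphenyl)iodonium 4-methylbenzenesulfonate
Product: 5 2-(2,4-dibromophenoxy)-1-fluoro-4-nitrobenzene
Conditions: t-BuOK, THF, 0 °C; then 3 (slight excess), rt to 40 °C
Reagents that add atoms: none
Why: Metal-free O-arylation of a phenoxide with a diaryliodonium salt: ligand exchange at iodine, then ligand coupling, in which the electron-poor, ortho-substituted dibromophenyl group is transferred in preference to the electron-rich trimethoxyphenyl dummy. The mild temperature and low-polarity solvent should keep the phenoxide from displacing the activated fluoride of the product, and no C–Br bond is touched because no transition metal is present.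

Step 3
Reactants: 5 2-(2,4-dibromophenoxy)-1-fluoro-4-nitrobenzene; 6 2,4-dibromo-6-methoxyphenol
Product: 7 1,5-dibromo-2-[2-(2,4-dibromophenoxy)-4-nitrophenoxy]-3-methoxybenzene
Conditions: K2CO3, DMF, 90 °C
Reagents that add atoms: none
Why: Nucleophilic aromatic substitution by addition–elimination: the phenoxide of 6 adds at the fluorine-bearing carbon para to the nitro group, which stabilises the Meisenheimer intermediate, and fluoride leaves. The dibromophenoxy group is meta to the nitro group and the aryl bromides are unactivated, so only fluoride is displaced.

Step 4
Reactants: 7 1,5-dibromo-2-[2-(2,4-dibromophenoxy)-4-nitrophenoxy]-3-methoxybenzene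
Product: 8 4-(2,4-dibromo-6-methoxyphenoxy)-3-(2,4-dibromophenoxy)aniline
Conditions: Fe, NH4Cl, EtOH/H2O, 80 °C
Reagents that add atoms: none
Why: Béchamp-type reduction of the nitro group by electron transfer from iron under nearly neutral conditions. Unlike catalytic hydrogenation it leaves aryl bromides and diaryl ethers untouched.

Step 5
Reactants: 8 4-(2,4-dibromo-6-methoxyphenoxy)-3-(2,4-dibromophenoxy)aniline
Product: 9 2,6-dibromo-4-(2,4-dibromo-6-methoxyphenoxy)-3-(2,4-dibromophenoxy)aniline
Conditions: NBS (2.05 equiv), DMF, 0 °C to rt, dark
Reagents that add atoms: N-bromosuccinimide, O=C1CCC(=O)N1Br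
Why: NBS in DMF delivers electrophilic bromine, and substitution runs through arenium ions on the ring that best carries positive charge, the aminated ring B; the closest known reaction type is the ortho,ortho-dibromination of para-substituted anilines. No ring closes and no stereocenter forms; two C–Br bonds are made, at b5 and then at b3. The step needs ring B to react before rings A and C, and b3 before b6. Ring selectivity should follow because the free amino group is by far the strongest donor in 8, while rings A and C each carry two bromines and only ether donors. Site selectivity should follow because the para position of the amine (b1) is taken by oxygen, leaving only its ortho positions: b5 is also para to the b2 oxygen and should react first, b3 is ortho to both nitrogen and the b2 oxygen and should follow, and b6 is meta to nitrogen. Two equivalents at low temperature leave no reagent for the anisole ring A.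

Step 6
Reactants: 9 2,6-dibromo-4-(2,4-dibromo-6-methoxyphenoxy)-3-(2,4-dibromophenoxy)aniline
Product: 11 1,2,3-tribromo-5-(2,4-dibromo-6-methoxyphenoxy)-4-(2,4-dibromophenoxy)benzene, via arenediazonium bromide 10 (not isolated)
Conditions: t-BuONO, CuBr2, MeCN, 0 to 60 °C
Reagents that add atoms: copper dibromide CuBr2, Br[Cu]Br; tert-butyl nitrite, CC(C)(C)ON=O (nitrogen of 10 only)
Why: Non-aqueous Sandmeyer bromination: the alkyl nitrite diazotises the weakly basic, doubly ortho-substituted aniline, copper-mediated electron transfer releases N2, and the aryl radical takes bromine from CuBr2. The radical at b4 has bromine on both sides and the ether oxygens meta and para, so Pschorr-type ring closure is impossible, and MeCN is a poor hydrogen donor.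

Step 7
Reactants: 11 1,2,3-tribromo-5-(2,4-dibromo-6-methoxyphenoxy)-4-(2,4-dibromophenoxy)benzene
Product: 12 bromoiesol A (3,5-dibromo-2-[3,4,5-tribromo-2-(2,4-dibromophenoxy)phenoxy]phenol)
Conditions: BBr3, CH2Cl2, −78 °C to rt; then H2O
Reagents that add atoms: none
Why: Lewis-acid cleavage of an aryl methyl ether: BBr3 binds the methoxy oxygen and bromide attacks the methyl carbon in an SN2 step, and hydrolysis frees the phenol. The diaryl ether bonds have no sp3 carbon to attack and the aryl bromides are inert.

## Compound list

1 | 2,4-dibromo-1-iodobenzene | Brc1ccc(I)c(Br)c1 | starting material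
2 | 2,4-dibromo-1-[hydroxy(tosyloxy)iodo]benzene | Cc1ccc(cc1)S(=O)(=O)OI(O)c1ccc(Br)cc1Br | intermediate (not isolated)
3 | (2,4-dibromophenyl)(2,4,6-trimethoxyphenyl)iodonium 4-methylbenzenesulfonate | COc1cc(OC)c([I+]c2ccc(Br)cc2Br)c(OC)c1.Cc1ccc(cc1)S(=O)(=O)[O-] | intermediate
4 | 2-fluoro-5-nitrophenol | Oc1cc([N+](=O)[O-])ccc1F | starting material
5 | 2-(2,4-dibromophenoxy)-1-fluoro-4-nitrobenzene | [O-][N+](=O)c1ccc(F)c(Oc2ccc(Br)cc2Br)c1 | intermediate
6 | 2,4-dibromo-6-methoxyphenol | COc1cc(Br)cc(Br)c1O | starting material
7 | 1,5-dibromo-2-[2-(2,4-dibromophenoxy)-4-nitrophenoxy]-3-methoxybenzene | [O-][N+](=O)c1ccc(Oc2c(Br)cc(Br)cc2OC)c(Oc2ccc(Br)cc2Br)c1 | intermediate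
8 | 4-(2,4-dibromo-6-methoxyphenoxy)-3-(2,4-dibromophenoxy)aniline | Nc1ccc(Oc2c(Br)cc(Br)cc2OC)c(Oc2ccc(Br)cc2Br)c1 | intermediate
9 | 2,6-dibromo-4-(2,4-dibromo-6-methoxyphenoxy)-3-(2,4-dibromophenoxy)aniline | Nc1c(Br)cc(Oc2c(Br)cc(Br)cc2OC)c(Oc2ccc(Br)cc2Br)c1Br | intermediate
10 | 2,6-dibromo-4-(2,4-dibromo-6-methoxyphenoxy)-3-(2,4-dibromophenoxy)benzenediazonium bromide | N#[N+]c1c(Br)cc(Oc2c(Br)cc(Br)cc2OC)c(Oc2ccc(Br)cc2Br)c1Br.[Br-] | intermediate (not isolated)
11 | 1,2,3-tribromo-5-(2,4-dibromo-6-methoxyphenoxy)-4-(2,4-dibromophenoxy)benzene | COc1cc(Br)cc(Br)c1Oc1cc(Br)c(Br)c(Br)c1Oc1ccc(Br)cc1Br | intermediate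
12 | bromoiesol A (3,5-dibromo-2-[3,4,5-tribromo-2-(2,4-dibromophenoxy)phenoxy]phenol) | Oc1cc(Br)cc(Br)c1Oc1cc(Br)c(Br)c(Br)c1Oc1ccc(Br)cc1Br | target

## Step count and risks

Total: 7 steps. Longest linear sequence: 7 steps (1 to 12); compounds 4 and 6 enter as purchased pieces.

**Step 5 (key step).** The second substitution, at b3 between the amino group and the bulky dibromophenoxy group, may lag behind the first. Forcing it would let N-bromination and oxidation of the electron-rich aminodiaryl ether compete, or bromination of ring A next to the methoxy group. The fallback lets the b2 oxygen, not the nitrogen, direct both bromines before either ether exists. It sets out from 4: Br2 (two equivalents) in AcOH brominates ortho and para to the hydroxyl, the same carbons b3 and b5, to give 2,4-dibromo-6-fluoro-3-nitrophenol F1. Its potassium phenoxide is arylated with 3 as in step 2 to 1,3-dibromo-4-(2,4-dibromophenoxy)-5-fluoro-2-nitrobenzene F2. Fluoride displacement by 6 as in step 3 gives 1,3-dibromo-5-(2,4-dibromo-6-methoxyphenoxy)-4-(2,4-dibromophenoxy)-2-nitrobenzene F3. The nitro group, twisted by two ortho bromines, would activate less by resonance; the inductive pull of the same bromines, meta to the fluoride, should partly make up for this. Reduction with Fe as in step 4 comes back to the route at 9.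

**Step 2.** Phenoxide of 4 not yet arylated may attack the activated fluoride of product 5 and build oligoethers, more so if aryl transfer to the weakly nucleophilic nitrophenoxide is slow. The fallback makes the b1–O bond first and the O–c1 bond last, when no fluoride remains. It sets out from 4: benzyl bromide and K2CO3 in DMF at rt give 2-(benzyloxy)-1-fluoro-4-nitrobenzene F4. Displacement of fluoride by 6 (K2CO3, DMF) gives 2-[2-(benzyloxy)-4-nitrophenoxy]-1,5-dibromo-3-methoxybenzene F5. BCl3 with pentamethylbenzene in CH2Cl2 at −78 °C removes the benzyl group without hydrogenolysis and without touching the methyl ether, giving 2-(2,4-dibromo-6-methoxyphenoxy)-5-nitrophenol F6. The phenoxide of F6 is arylated with 3 under the step 2 conditions, and the route is rejoined at 7.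

**Step 3.** Addition of the di-ortho-substituted, weakly basic phenoxide to a carbon with an aryloxy neighbour may be slow. Long heating would let hydroxide from traces of water, or dimethylamine from the solvent, take the fluoride instead. The fallback reverses the polarity of this bond and makes it by aryl transfer from trivalent iodine as well. It sets out from 5: aqueous KOH in DMSO replaces fluoride by the small hydroxide to give 2-(2,4-dibromophenoxy)-4-nitrophenol F7. In parallel, purchased 2,4-dibromo-6-methoxyaniline F8 is diazotised (NaNO2, H2SO4) and treated with KI to give 1,5-dibromo-2-iodo-3-methoxybenzene F9. The one-pot procedure of step 1 turns F9 into (2,4-dibromo-6-methoxyphenyl)(2,4,6-trimethoxyphenyl)iodonium 4-methylbenzenesulfonate F10. Arylation of the potassium phenoxide of F7 with F10 comes back to the route at 7.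

**Step 6.** Diazotisation of the hindered, weakly basic aniline may be incomplete, leading to self-coupling. The aryl radical may also abstract hydrogen before it meets bromine, leaving b4–H. The fallback separates diazotisation from bromide delivery and avoids the radical. It sets out from 9: diazotisation with NaNO2 in H2SO4/AcOH at 0 °C and quenching into pyrrolidine with K2CO3 gives the isolable triazene (E)-1-{[2,6-dibromo-4-(2,4-dibromo-6-methoxyphenoxy)-3-(2,4-dibromophenoxy)phenyl]diazenyl}pyrrolidine F11. Bromotrimethylsilane in MeCN at 60 °C should regenerate the diazonium ion paired with bromide and collapse it to the aryl bromide, rejoining the route at 11.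

## Further compounds

F1 | step 5 | 2,4-dibromo-6-fluoro-3-nitrophenol | Oc1c(Br)c([N+](=O)[O-])c(Br)cc1F
F2 | step 5 | 1,3-dibromo-4-(2,4-dibromophenoxy)-5-fluoro-2-nitrobenzene | [O-][N+](=O)c1c(Br)cc(F)c(Oc2ccc(Br)cc2Br)c1Br
F3 | step 5 | 1,3-dibromo-5-(2,4-dibromo-6-methoxyphenoxy)-4-(2,4-dibromophenoxy)-2-nitrobenzene | [O-][N+](=O)c1c(Br)cc(Oc2c(Br)cc(Br)cc2OC)c(Oc2ccc(Br)cc2Br)c1Br
F4 | step 2 | 2-(benzyloxy)-1-fluoro-4-nitrobenzene | [O-][N+](=O)c1ccc(F)c(OCc2ccccc2)c1
F5 | step 2 | 2-[2-(benzyloxy)-4-nitrophenoxy]-1,5-dibromo-3-methoxybenzene | [O-][N+](=O)c1ccc(Oc2c(Br)cc(Br)cc2OC)c(OCc2ccccc2)c1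
F6 | step 2 | 2-(2,4-dibromo-6-methoxyphenoxy)-5-nitrophenol | Oc1cc([N+](=O)[O-])ccc1Oc1c(Br)cc(Br)cc1OC
F7 | step 3 | 2-(2,4-dibromophenoxy)-4-nitrophenol | Oc1ccc([N+](=O)[O-])cc1Oc1ccc(Br)cc1Br
F8 | step 3 | 2,4-dibromo-6-methoxyaniline | COc1cc(Br)cc(Br)c1N
F9 | step 3 | 1,5-dibromo-2-iodo-3-methoxybenzene | COc1cc(Br)cc(Br)c1I
F10 | step 3 | (2,4-dibromo-6-methoxyphenyl)(2,4,6-trimethoxyphenyl)iodonium 4-methylbenzenesulfonate | COc1cc(OC)c([I+]c2c(Br)cc(Br)cc2OC)c(OC)c1.Cc1ccc(cc1)S(=O)(=O)[O-]
F11 | step 6 | (E)-1-{[2,6-dibromo-4-(2,4-dibromo-6-methoxyphenoxy)-3-(2,4-dibromophenoxy)phenyl]diazenyl}pyrrolidine | C1CCN(C1)/N=N/c1c(Br)cc(Oc2c(Br)cc(Br)cc2OC)c(Oc2ccc(Br)cc2Br)c1Br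
A1 | alternative 1 | 1,2,3-tribromo-4-(2-bromophenoxy)-5-methoxybenzene | COc1cc(Br)c(Br)c(Br)c1Oc1ccccc1Br
A2 | alternative 1 | 2,3,4,4-tetrabromo-6-methoxycyclohexa-2,5-dien-1-one | COC1=CC(Br)(Br)C(Br)=C(Br)C1=O
A3 | alternative 1 | 2-(trimethylsilyl)phenyl trifluoromethanesulfonate | C[Si](C)(C)c1ccccc1OS(=O)(=O)C(F)(F)F
A4 | alternative 1 | benzyne (cyclohexa-1,3-dien-5-yne) | C1#CC=CC=C1
A5 | alternative 2 | pinacol 3,5-dibromo-2-[3,4,5-tribromo-2-(2,4-dibromophenoxy)phenoxy]phenylboronate | CC1(C)OB(c2cc(Br)cc(Br)c2Oc2cc(Br)c(Br)c(Br)c2Oc2ccc(Br)cc2Br)OC1(C)C
A6 | alternative 2 | pinacol {[3,4,5-tribromo-2-(2,4-dibromophenoxy)phenoxy]ethynyl}boronate | CC1(C)OB(C#COc2cc(Br)c(Br)c(Br)c2Oc2ccc(Br)cc2Br)OC1(C)C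
A7 | alternative 2 | 3,5-dibromo-2H-pyran-2-one | O=C1OC=C(Br)C=C1Br
A8 | alternative 3 | 3,5-dibromo-2-(2,4-dibromophenoxy)phenol | Oc1cc(Br)cc(Br)c1Oc1ccc(Br)cc1Br
A9 | alternative 3 | rac-4-bromo-2-(2,4-dibromophenoxy)cyclopent-2-en-1-one | O=C1CC(Br)C=C1Oc1ccc(Br)cc1Br
A10 | alternative 3 | phenyl(tribromomethyl)mercury PhHgCBr3 | BrC(Br)(Br)[Hg]c1ccccc1
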